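All runs are calculated for an exercise, noise included.

The constants are hidden, so you read them from the two earlier runs, and you work with x, the fraction of X left, not with what was made. X may react with Q to Z, pair reversibly to E, or go to D, and E may crystallise as G.

| flask | X | Q | temperature | remark | time |
|---|---|---|---|---|---|
| south-east | 10 mM | 1 mM | 60 °C | run made earlier |  |
| south-west | 10 mM | 1.5 mM | 82 °C | run made earlier |  |
| Tuesday's | 10 mM | 2.00 mM |  | at 50 °C until 25 min, from then on at 90 °C | 80 min |
| Sunday's | 10 mM | 2.00 mM |  | at 90 °C throughout | 80 min |

| run | time / min | E / % | X / % |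
|---|---|---|---|
| south-east | 3.00 | 41 | 48 |
| south-east | 10.0 | 66 | 25 |
| south-east | 20.0 | 77 | 14 |
| south-east | 25.0 | 79 | 13 |
| south-east | 40.0 | 80 | 8 |
| south-east | 50.0 | 82 | 7 |
| south-west | 1.33 | 42 | 44 |
| south-west | 2.00 | 50 | 34 |
| south-west | 4.00 | 62 | 21 |
| south-west | 6.00 | 66 | 17 |
| south-west | 10.0 | 72 | 11 |
| south-west | 15.0 | 74 | 8 |

(readings scatter by 1.5 percentage points)

- which one finishes higher in amount of E, in percent of the X charged ("neither" within 2 percentage points) (Tuesday's / Sunday's / neither)
- amount of E at the end, in percent of the X charged, Tuesday's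
- amount of E at the end, in percent of the X charged, Sunday's

- in percentages every species weighs as the X in it: one E or G counts as two
- for E the G are counted in
- as a solid, counted per litre of solution: G
- candidate steps: X + Q -> Z; 2 X <-> E; G <-> E; X -> D

At the first reading the south-east run is missing 11.0% of its X and the south-west run 14.0%, close to their ratios of Q to X, 10.0% and 15.0%. So take the Q toll, the charge of Q over the charge of X, read as the share of the X charged that ends in Z once Q is used up; for Tuesday's and Sunday's flasks it is 20.0%. In Tuesday's and Sunday's flasks it leaves E a ceiling of 80.0%.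

In the readings 1/x climbs roughly in a straight line, which fits X pairing up; the slopes read off the early readings, with their scatter, are 0.274 min⁻¹ in the south-east run and 0.932 min⁻¹ in the south-west run. Going down to 50 °C, I divide the first by the square root of their ratio, a rough scaling of my own, and get 0.148 min⁻¹.

So my curve for Tuesday's flask, with the toll taken as paid at the start, begins at x = 80.0% and falls at a rate of 0.0947 min⁻¹, as a fraction of the charge. It has halved by 8.42 min, and it reaches 20.2% at the change of temperature, with E near 59.8%. After that E bends over below the ceiling. The last south-west reading is missing 18.0%, above its toll of 15.0% by 3 percentage points against a scatter of 1.5 points, so heat may feed D. Sunday's flask stays hot longer than Tuesday's, 80 min against 55.0 min, so I expect Tuesday's to finish higher.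

The forecast agrees on Tuesday's, with 71% against 68% for Sunday's, and says: “So X → D is slow but strongly temperature dependent”.

The flasks give 64.1% for Tuesday's and 57.0% for Sunday's, so Tuesday's does finish higher, but 6.9 points and 11 points below the forecast.

X + Q → Z (k = 0.520 M⁻¹ s⁻¹, Ea = 50.0 kJ mol⁻¹); 2 X ⇌ E (K = 2500 M⁻¹, k = 0.160 M⁻¹ s⁻¹, Ea = 41.0 kJ mol⁻¹, ΔH = −32.0 kJ mol⁻¹); G ⇌ E, rate k3*(cs3 - [E]) while solid is left; crystals form when [E] > cs3 (solubility = 0.340 mM, k = 0.0750 s⁻¹); X → D (k = 4.90 × 10⁻⁶ s⁻¹, Ea = 110 kJ mol⁻¹); (constants at 50 °C) In Tuesday's flask the half-life of Q by its step with X was 3.8 min at 2.90 min, far shorter than the 80 min of the run, and at the end Q, the limiting reagent of that step, stands at 0% of its charge, with Z at 20.0%, the toll. A neighbour flask like Tuesday's but with 1.2 mM of Q has a toll of 12.0% and a ceiling of 88.0%; its Z stands at 12.0% and its E at 71.9%.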